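The route rests on cutting the central benzene ring (ring B) into a four-carbon cyclobutenone and a two-carbon methyl ynol ether. Ring B shows C–OH and C–OMe in a meta relationship, a benzyl-bearing carbon between them and its only C–H beside C–OMe. The arylethyl- and second benzyl-bearing carbons sit side by side on the rest of the ring. This array maps atom for atom onto a Danheiser benzannulation product. One thermal operation makes three ring C–C bonds, places all five substituents and frees the phenol already distinct from the methyl ether. Its precursors are racemic 4-(4-benzyloxybenzyl)-3-(arylethyl)cyclobutenone and a benzyl-substituted 1-methoxyalkyne; the outer arenes are purchased.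

Key step: step 7

Remark on the chemistry: the target is achiral. Every four-membered-ring intermediate is handled as the racemate, because its sp3 ring carbon becomes sp2 when ring B aromatises.

Step 1
Reactants: 1 3-(4-benzyloxyphenyl)propanoic acid
Product: 2 3-(4-benzyloxyphenyl)propanoyl chloride
Conditions: (COCl)2 (1.2 equiv), DMF (cat.), CH2Cl2, 0 °C to rt; concentrate, use crude
Reagents that add atoms: oxalyl chloride, O=C(Cl)C(=O)Cl
Why: DMF-catalysed (Vilsmeier-type) acid chloride formation runs cold and without Lewis acid, so the aryl benzyl ether survives and all by-products leave as gases.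

Step 2
Reactants: 2 3-(4-benzyloxyphenyl)propanoyl chloride; 3 ethoxyacetylene
Product: 5 rac-4-(4-benzyloxybenzyl)-3-ethoxycyclobut-2-en-1-one, via ketene 4 (not isolated)
Conditions: 3 (3 equiv, hexane solution), Et3N (1.3 equiv), Et2O, 0 °C; 2 in Et2O added by syringe pump over several hours; then rt
Reagents that add atoms: none
Why: Amine-induced dehydrochlorination gives aldoketene 4, which is trapped in a ketene–ynol ether (2+2) cycloaddition where the nucleophilic terminal CH of 3 bonds to the ketene carbonyl carbon, so OEt lands on C3 and the benzyl group on the racemic sp3 carbon C4, while slow addition into excess 3 keeps the ketene dilute and suppresses its dimerisation.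

Step 3
Reactants: 6 1-(2-bromoethyl)-3-methoxybenzene
Product: 7 2-(3-methoxyphenyl)ethylmagnesium bromide (titrated THF solution)
Conditions: Mg turnings (1.5 equiv), I2 (cat.), THF, slow addition, rt to 40 °C
Reagents that add atoms: magnesium, [Mg]
Why: Grignard formation by magnesium insertion into a primary C–Br bond is routine, slow addition limits Wurtz coupling, and the aryl methyl ether is inert.

Step 4
Reactants: 5 rac-4-(4-benzyloxybenzyl)-3-ethoxycyclobut-2-en-1-one; 7 2-(3-methoxyphenyl)ethylmagnesium bromide
Product: 9 rac-4-(4-benzyloxybenzyl)-3-[2-(3-methoxyphenyl)ethyl]cyclobut-2-en-1-one, via cyclobutenol 8 (not isolated)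
Conditions: 7 (1.2 equiv), THF, −78 °C; then 1 M aq HCl, 0 °C to rt
Reagents that add atoms: water, O
Why: This is a Stork–Danheiser-type transposition, in which 1,2-addition to the vinylogous ester carbonyl (C4 enolisation is disfavoured because the enolate would be cyclobutadiene-like) is followed by acid ionisation of the tertiary allylic alcohol, capture by water and loss of ethanol, and because C4 adjoins both C1 and C3 of the four-membered ring the benzyl group stays on the sp3 carbon next to the new carbonyl.

Step 5
Reactants: 10 chloroacetaldehyde dimethyl acetal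
Product: 12 methoxyacetylene (cold THF solution), via sodium methoxyacetylide 11 (not isolated)
Conditions: NaNH2 (3.1 equiv), liquid NH3, −33 °C; NH3 evaporated; cold saturated aq NaCl, −70 °C; distilled into a −78 °C trap, dried, diluted with THF
Reagents that add atoms: none
Why: Two successive amide-induced β-eliminations (of methanol and of HCl) and deprotonation give the acetylide, and protonation with distillation of the low-boiling alkyne removes the methoxide and ammonia that would otherwise compete for the very reactive benzylic bromide in the next step.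

Step 6
Reactants: 12 methoxyacetylene; 13 4-benzyloxybenzyl bromide
Product: 15 1-(benzyloxy)-4-(3-methoxyprop-2-yn-1-yl)benzene, via lithium methoxyacetylide 14 (not isolated)
Conditions: n-BuLi (1.0 equiv on 12), THF, −78 °C; then 13 (0.75 equiv), DMPU, −78 to 0 °C; aq NaHCO3 work-up, Et3N-deactivated silica
Reagents that add atoms: none
Why: This is an SN2 C-alkylation of a lithium alkoxyacetylide with a benzylic bromide in a dipolar cosolvent, where exact stoichiometry of n-BuLi leaves no base stronger than the acetylide and the non-acidic isolation protects the ynol ether from hydration.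

Step 7
Reactants: 9 rac-4-(4-benzyloxybenzyl)-3-[2-(3-methoxyphenyl)ethyl]cyclobut-2-en-1-one; 15 1-(benzyloxy)-4-(3-methoxyprop-2-yn-1-yl)benzene
Product: 20 2,6-bis(4-benzyloxybenzyl)-3-methoxy-5-[2-(3-methoxyphenyl)ethyl]phenol, via vinylketene 16 (not isolated), via alkenylcyclobutenone 17 (not isolated), via dienylketene 18 (not isolated), via cyclohexadienone 19 (not isolated)
Conditions: 15 (1.5 equiv), degassed toluene (0.5 M), sealed tube, 80 °C then 110 °C
Reagents that add atoms: none
Why: Danheiser benzannulation: heating opens 9 by conrotatory 4π cleavage of the C1–C4 bond, the benzyl group turning outward, to give (E)-vinylketene 16, whose ketene C=C bond is captured by the electron-rich ynol ether 15 in a (2+2) cycloaddition that forms the C(=O)–C(benzyl) and C(OMe)–CH bonds of 17. Reversible 4π opening of 17 gives dienylketene 18, and the isomer with the alkenyl arm turned inward undergoes disrotatory 6π electrocyclisation, joining the benzyl-bearing diene terminus to the ketene carbon and closing six-membered ring B as dienone 19, which enolises irreversibly to phenol 20. The closest known reaction type is the thermal union of 3-alkylcyclobutenones with 1-methoxyalk-1-ynes to give resorcinol monomethyl ethers. No stereocentre is created, and the racemic sp3 carbon of 9 ends as an aromatic carbon. The one selectivity needed is the orientation of the (2+2) step, and the polarisation of 15 secures it: the benzyl-bearing carbon β to oxygen is the nucleophilic one and bonds to the ketene carbonyl carbon, so C–OMe ends beside the former α-CH and meta to C–OH. A methyl ynol ether cannot lose an alkene by retro-ene fragmentation at this temperature, and the two ortho benzyl groups shield the new phenol from acylation by 16.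

Step 8
Reactants: 20 2,6-bis(4-benzyloxybenzyl)-3-methoxy-5-[2-(3-methoxyphenyl)ethyl]phenol
Product: 21 2,6-bis(4-hydroxybenzyl)-3-methoxy-5-[2-(3-methoxyphenyl)ethyl]phenol (CNP0201265.0)
Conditions: H2 (1 atm), 10% Pd/C, EtOAc–EtOH, rt
Reagents that add atoms: none
Why: Catalytic hydrogenolysis cleaves only the two ArO–CH2Ph bonds, since the diarylmethane and bibenzyl C–C bonds, the aryl methyl ethers and the arenes are inert under neutral, atmospheric-pressure conditions.

Compound list
1 | 3-(4-benzyloxyphenyl)propanoic acid | O=C(O)CCc1ccc(OCc2ccccc2)cc1 | starting material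
2 | 3-(4-benzyloxyphenyl)propanoyl chloride | O=C(Cl)CCc1ccc(OCc2ccccc2)cc1 | intermediate
3 | ethoxyacetylene | CCOC#C | starting material
4 | (4-benzyloxybenzyl)ketene, 3-(4-benzyloxyphenyl)prop-1-en-1-one (formed in situ) | O=C=CCc1ccc(OCc2ccccc2)cc1 | intermediate
5 | rac-4-(4-benzyloxybenzyl)-3-ethoxycyclobut-2-en-1-one | CCOC1=CC(=O)C1Cc1ccc(OCc2ccccc2)cc1 | intermediate
6 | 1-(2-bromoethyl)-3-methoxybenzene | COc1cccc(CCBr)c1 | starting material
7 | 2-(3-methoxyphenyl)ethylmagnesium bromide | COc1cccc(CC[Mg]Br)c1 | intermediate
8 | 4-(4-benzyloxybenzyl)-3-ethoxy-1-[2-(3-methoxyphenyl)ethyl]cyclobut-2-en-1-ol (racemic diastereomer mixture, formed in situ) | CCOC1=CC(O)(CCc2cccc(OC)c2)C1Cc1ccc(OCc2ccccc2)cc1 | intermediate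
9 | rac-4-(4-benzyloxybenzyl)-3-[2-(3-methoxyphenyl)ethyl]cyclobut-2-en-1-one | O=C1C=C(CCc2cccc(OC)c2)C1Cc1ccc(OCc2ccccc2)cc1 | intermediate
10 | chloroacetaldehyde dimethyl acetal | COC(CCl)OC | starting material
11 | sodium methoxyacetylide (formed in situ) | [Na+].[C-]#COC | intermediate
12 | methoxyacetylene | COC#C | intermediate
13 | 4-benzyloxybenzyl bromide | BrCc1ccc(OCc2ccccc2)cc1 | starting material
14 | lithium methoxyacetylide (formed in situ) | [Li]C#COC | intermediate
15 | 1-(benzyloxy)-4-(3-methoxyprop-2-yn-1-yl)benzene | COC#CCc1ccc(OCc2ccccc2)cc1 | intermediate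
16 | (3E)-5-(4-benzyloxyphenyl)-3-[2-(3-methoxyphenyl)ethyl]penta-1,3-dien-1-one (vinylketene, formed in situ) | O=C=C/C(CCc1cccc(OC)c1)=C/Cc1ccc(OCc2ccccc2)cc1 | intermediate
17 | rac-2-(4-benzyloxybenzyl)-3-methoxy-4-[(E)-1-(4-benzyloxyphenyl)-5-(3-methoxyphenyl)pent-2-en-3-yl]cyclobut-2-en-1-one (formed in situ) | O=C1C(Cc2ccc(OCc3ccccc3)cc2)=C(OC)C1/C(CCc1cccc(OC)c1)=C/Cc1ccc(OCc2ccccc2)cc1 | intermediate
18 | (3E,5E)-2-(4-benzyloxybenzyl)-7-(4-benzyloxyphenyl)-3-methoxy-5-[2-(3-methoxyphenyl)ethyl]hepta-1,3,5-trien-1-one (dienylketene, ketene carbon chain and alkenyl arm cis across the C(OMe)=CH bond, formed in situ) | O=C=C(Cc1ccc(OCc2ccccc2)cc1)/C(OC)=C\C(CCc1cccc(OC)c1)=C\Cc1ccc(OCc2ccccc2)cc1 | intermediate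
19 | rac-2,6-bis(4-benzyloxybenzyl)-3-methoxy-5-[2-(3-methoxyphenyl)ethyl]cyclohexa-2,4-dien-1-one (formed in situ) | O=C1C(Cc2ccc(OCc3ccccc3)cc2)=C(OC)C=C(CCc2cccc(OC)c2)C1Cc1ccc(OCc2ccccc2)cc1 | intermediate
20 | 2,6-bis(4-benzyloxybenzyl)-3-methoxy-5-[2-(3-methoxyphenyl)ethyl]phenol | COc1cccc(CCc2cc(OC)c(Cc3ccc(OCc4ccccc4)cc3)c(O)c2Cc2ccc(OCc3ccccc3)cc2)c1 | intermediate
21 | 2,6-bis(4-hydroxybenzyl)-3-methoxy-5-[2-(3-methoxyphenyl)ethyl]phenol (CNP0201265.0, achiral) | COc1cccc(CCc2cc(OC)c(Cc3ccc(O)cc3)c(O)c2Cc2ccc(O)cc2)c1 | target

Total step count: 8.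
Longest linear sequence: 5 steps (1 to 2 to 5 to 9 to 20 to 21, that is steps 1, 2, 4, 7 and 8). The Grignard branch (step 3) and the alkyne branch (steps 5 and 6) run in parallel.

Steps most likely to fail

**Step 2.** The aldoketene may dimerise or oligomerise faster than it is trapped, and the ammonium salt may degrade the ynol ether.
- The fallback gives up both the ketene and the ethoxy relay. It sets out from 2 and 6.
- Acid chloride 2 is treated with dimethylamine to give N,N-dimethyl-3-(4-benzyloxyphenyl)propanamide F1.
- Bromide 6 is substituted with LiC≡CH·H2NCH2CH2NH2 in DMSO to give 1-(but-3-yn-1-yl)-3-methoxybenzene F2.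
- Activation of F1 with Tf2O and 2,4,6-collidine in 1,2-dichloroethane generates the keteniminium triflate F3. This electrophile is much stronger than the ketene and does not self-condense.
- In a keteniminium–alkyne (2+2) cycloaddition F3 takes up F2, with the alkyne CH terminus bonding to the central cumulene carbon, to give the cyclobuteniminium triflate F4.
- Aqueous hydrolysis comes back to the route at 9 and bypasses steps 2 to 4.

**Step 6.** The doubly activated (benzylic and propargylic) CH2 of the product may be deprotonated by unreacted acetylide, which would cause propargyl-to-allene isomerisation. The ynol ether may also hydrate during isolation.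
- The fallback makes the triple bond by elimination instead of alkylation. It sets out from 1.
- Fischer esterification (MeOH, cat. H2SO4) gives methyl 3-(4-benzyloxyphenyl)propanoate F5.
- Enolisation with LiN(i-Pr)2 and O-phosphorylation with ClP(O)(OEt)2 gives the ketene acetal phosphate, 3-(4-benzyloxyphenyl)-1-methoxyprop-1-en-1-yl diethyl phosphate F6.
- β-Elimination of diethyl phosphate with t-BuLi in THF at very low temperature comes back to the route at 15.

**Step 7.** The hindered internal ynol ether may capture the vinylketene too slowly. Ketene self-consumption, O-acylation of the product phenol or stalling before the second ring opening could then take over.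
- The fallback lowers the steric load of the annulation and attaches the second benzyl unit afterwards. It sets out from 9 and 12.
- The same thermal cascade with the unhindered terminal alkyne 12 (sealed tube, toluene, 80 °C) gives 2-(4-benzyloxybenzyl)-5-methoxy-3-[2-(3-methoxyphenyl)ethyl]phenol F7.
- Magnesium-mediated ortho-formylation (MgCl2, Et3N, paraformaldehyde, MeCN, reflux) can reach only the one free ortho carbon, between C–OH and C–OMe. It gives 3-(4-benzyloxybenzyl)-2-hydroxy-6-methoxy-4-[2-(3-methoxyphenyl)ethyl]benzaldehyde F8.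
- Addition of 4-benzyloxyphenylmagnesium bromide (2.2 equiv, THF, 0 °C) gives racemic 6-(4-benzyloxybenzyl)-2-[(4-benzyloxyphenyl)(hydroxy)methyl]-3-methoxy-5-[2-(3-methoxyphenyl)ethyl]phenol F9.
- Hydrogenolysis under the conditions of step 8 with a little AcOH removes the doubly benzylic hydroxyl group together with both benzyl ethers. This comes back to the route at 21.

Further compounds
F1 | step 2 | N,N-dimethyl-3-(4-benzyloxyphenyl)propanamide | CN(C)C(=O)CCc1ccc(OCc2ccccc2)cc1
F2 | step 2 | 1-(but-3-yn-1-yl)-3-methoxybenzene | C#CCCc1cccc(OC)c1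
F3 | step 2 | keteniminium triflate, N-[3-(4-benzyloxyphenyl)prop-1-en-1-ylidene]-N-methylmethanaminium trifluoromethanesulfonate | C[N+](C)=C=CCc1ccc(OCc2ccccc2)cc1.[O-]S(=O)(=O)C(F)(F)F
F4 | step 2 | cyclobuteniminium triflate, racemic N-{4-(4-benzyloxybenzyl)-3-[2-(3-methoxyphenyl)ethyl]cyclobut-2-en-1-ylidene}-N-methylmethanaminium trifluoromethanesulfonate | C[N+](C)=C1C=C(CCc2cccc(OC)c2)C1Cc1ccc(OCc2ccccc2)cc1.[O-]S(=O)(=O)C(F)(F)F
F5 | step 6 | methyl 3-(4-benzyloxyphenyl)propanoate | COC(=O)CCc1ccc(OCc2ccccc2)cc1
F6 | step 6 | 3-(4-benzyloxyphenyl)-1-methoxyprop-1-en-1-yl diethyl phosphate (alkene isomer mixture) | CCOP(=O)(OCC)OC(OC)=CCc1ccc(OCc2ccccc2)cc1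
F7 | step 7 | 2-(4-benzyloxybenzyl)-5-methoxy-3-[2-(3-methoxyphenyl)ethyl]phenol | COc1cccc(CCc2cc(OC)cc(O)c2Cc2ccc(OCc3ccccc3)cc2)c1
F8 | step 7 | 3-(4-benzyloxybenzyl)-2-hydroxy-6-methoxy-4-[2-(3-methoxyphenyl)ethyl]benzaldehyde | COc1cccc(CCc2cc(OC)c(C=O)c(O)c2Cc2ccc(OCc3ccccc3)cc2)c1
F9 | step 7 | racemic 6-(4-benzyloxybenzyl)-2-[(4-benzyloxyphenyl)(hydroxy)methyl]-3-methoxy-5-[2-(3-methoxyphenyl)ethyl]phenol | COc1cccc(CCc2cc(OC)c(C(O)c3ccc(OCc4ccccc4)cc3)c(O)c2Cc2ccc(OCc3ccccc3)cc2)c1
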